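## Retrosynthetic overview

Numbering: decalin C1–C8a (ring A = C1, C2, C3, C4, C4a, C8a; ring B = C4a, C5–C8, C8a), exocyclic C1'–C3' on C2, side chain C9–C15 on C1.

1. The side chain C10–C15 is cut back to a C9 lactol (three Wittig olefinations, one Sharpless epoxidation); the (R)-carbinol C2' comes from a CBS reduction of the C2' ketone, which closes a temporary C9–O–C2' lactone.
2. The decalin is cut at C8–C8a (ring B) and C1–C2 (ring A): an allyl β-keto ester enolate at C8 adds to C8a of a 5,6-dihydropyran-2-one (C9(=O)–C1=C8a–C4a–C4–O), the lactone enolate adds through C1 to an ynone at C2, and the C4–O bond is then broken by elimination.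
3. Enabling feature: C8a is β to C1, and C1 carries a carbon (C9) that can be at the acid level; C4 lies 1,4 to C1 across ring A and is sp2 in the target, so a temporary lactone C9–C1–C8a–C4a–C4–O can activate C8a, force the cis C4a/C8a fusion, relay C4 to C1, and leave as carboxylate when C3=C4 forms. The dienone C4=C3–C2=C1'–C2'(=O) supplies the acidifying carbonyl, and the 8-methyl makes C8 quaternary so the relay is not quenched.
4. Ring order: temporary δ-lactone, then ring B, then ring A, then lactone cleavage, all in step 17.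
5. The precursor is built from an auxiliary-controlled Michael addition (C6), a syn-aldol (C4a, C4), a Z-selective olefination/lactonisation and a β-keto ester homologation.

Key step: step 17

Remark on the chemistry: C3 (from the racemic α-centre of aldehyde 7) and C8 of the β-keto esters are carried as epimer mixtures and the alkyne carbinol as (S); all three centres are erased later (steps 17, 18 and 16), so their configuration is of no consequence.

## Route

Step 1
Reactants: 1 (S)-but-3-yn-2-ol
Product: 2 (S)-3-(tert-butyldimethylsilyloxy)but-1-yne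
Conditions: TBSCl, imidazole, CH2Cl2, 0 °C to rt
Reagents that add atoms: tert-butyldimethylsilyl chloride, CC(C)(C)[Si](C)(C)Cl
Why: Standard silylation of a secondary alcohol; the carbinol centre is only a placeholder for the later C2' ketone.

Step 2
Reactants: 2 (S)-3-(tert-butyldimethylsilyloxy)but-1-yne; 3 2-bromopropene
Product: 4 (S)-2-(tert-butyldimethylsilyloxy)-5-methylhex-5-en-3-yne
Conditions: Pd(PPh3)2Cl2 (cat.), CuI (cat.), Et3N, rt
Reagents that add atoms: none
Why: Sonogashira coupling of a terminal alkyne with a vinyl bromide.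

Step 3
Reactants: 4 (S)-2-(tert-butyldimethylsilyloxy)-5-methylhex-5-en-3-yne
Product: 6 (5S)-5-(tert-butyldimethylsilyloxy)-2-methylhex-3-yn-1-ol (C2 epimers), via B-alkyl-9-borabicyclononane adduct 5 (not isolated)
Conditions: 9-BBN, THF, 0 °C to rt; then NaOH, H2O2, 0 °C
Reagents that add atoms: hydrogen peroxide, OO
Why: Anti-Markovnikov hydroboration–oxidation in which 9-BBN should select the terminal 1,1-disubstituted alkene over the hindered internal alkyne; the new centre (later C3) forms unselectively, which is accepted.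

Step 4
Reactants: 6 (5S)-5-(tert-butyldimethylsilyloxy)-2-methylhex-3-yn-1-ol
Product: 7 (5S)-5-(tert-butyldimethylsilyloxy)-2-methylhex-3-ynal (C2 epimers), used at once
Conditions: Dess–Martin periodinane, NaHCO3, CH2Cl2, 0 °C
Reagents that add atoms: none
Why: Dess–Martin oxidation under buffered, non-basic conditions should avoid propargyl–allenyl isomerisation of the β,γ-alkynyl aldehyde.

Step 5
Reactants: 8 (R)-4-benzyl-3-propanoyl-1,3-oxazolidin-2-one; 9 tert-butyl acrylate
Product: 10 tert-butyl (4S)-5-[(4R)-4-benzyl-2-oxo-1,3-oxazolidin-3-yl]-4-methyl-5-oxopentanoate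
Conditions: TiCl3(Oi-Pr), i-Pr2NEt, CH2Cl2, 0 °C
Reagents that add atoms: none
Why: Auxiliary-controlled Michael addition of the chelated (Z)-chlorotitanium enolate to the acrylate on the face anti to the benzyl group sets C6 (S).

Step 6
Reactants: 10 tert-butyl ester imide
Product: 11 (4S)-5-[(4R)-4-benzyl-2-oxo-1,3-oxazolidin-3-yl]-4-methyl-5-oxopentanoic acid
Conditions: CF3CO2H, CH2Cl2, 0 °C to rt
Reagents that add atoms: none
Why: Acidolysis of the tert-butyl ester (loss of isobutene) leaves the imide untouched.

Step 7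
Reactants: 11 acid; 12 (R)-4-benzyl-1,3-thiazolidine-2-thione
Product: 13 N-acylthiazolidinethione of 11 (C8a thioimide, C7 oxazolidinone imide)
Conditions: EDC·HCl, DMAP (cat.), CH2Cl2, 0 °C to rt
Reagents that add atoms: none
Why: Carbodiimide N-acylation of the thiazolidinethione installs the aldol auxiliary at the unbranched C8a carboxyl.

Step 8
Reactants: 13 bis-imide; 7 aldehyde
Product: 14 Evans-syn aldol adduct (thioimide C8a(=O)–C4aH(CH2–C6)–C4H(OH)–C3H(CH3)–C≡C–CH(OTBS)CH3; C4a R, C4 S; C3 epimers)
Conditions: TiCl4, i-Pr2NEt, N-methyl-2-pyrrolidinone, CH2Cl2, 0 °C; then 7, −78 to 0 °C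
Reagents that add atoms: none
Why: Crimmins-type titanium aldol through the non-chelated chair transition state of the (Z)-enolate of the (R)-thiazolidinethione sets C4a and C4 syn with auxiliary control; only the unbranched thioimide CH2 is enolised, the α-branched oxazolidinone imide is not.

Step 9
Reactants: 14 aldol adduct
Product: 15 triethylsilyl ether of 14
Conditions: Et3SiOTf, 2,6-lutidine, CH2Cl2, −78 °C
Reagents that add atoms: triethylsilyl trifluoromethanesulfonate, CC[Si](CC)(CC)OS(=O)(=O)C(F)(F)F
Why: Silylation blocks retro-aldol and β-elimination in the following reduction and olefination.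

Step 10
Reactants: 15 silyl ether
Product: 16 aldehyde at C8a (α-branched β-silyloxy aldehyde)
Conditions: i-Bu2AlH, CH2Cl2, −78 °C
Reagents that add atoms: none
Why: The twisted N-acylthiazolidinethione is reduced directly to the aldehyde at −78 °C, well before the α-branched oxazolidinone imide reacts.

Step 11
Reactants: 16 aldehyde; 17 methyl bis(2,2,2-trifluoroethyl)phosphonoacetate
Product: 18 (Z)-enoate (methyl ester, C1=C8a Z)
Conditions: KN(SiMe3)2, 18-crown-6, THF, −78 °C
Reagents that add atoms: none
Why: Still–Gennari olefination gives the (Z)-enoate needed for lactonisation, without epimerising C4a at low temperature.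

Step 12
Reactants: 18 (Z)-enoate imide
Product: 19 C7 carboxylic acid
Conditions: LiOH, H2O2, THF/H2O, 0 °C; then aq. Na2SO3; HCl to pH 3
Reagents that add atoms: hydrogen peroxide, OO
Why: Hydroperoxide cleaves the exocyclic imide carbonyl selectively and much faster than it touches the methyl enoate or the silyl ethers, with C6 retained.

Step 13
Reactants: 20 2,2,5-trimethyl-1,3-dioxane-4,6-dione; 21 prop-2-en-1-ol
Product: 22 3-(allyloxy)-2-methyl-3-oxopropanoic acid (monoallyl methylmalonate)
Conditions: toluene, 100 °C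
Reagents that add atoms: none
Why: Alcoholysis of the methyl Meldrum's acid opens the ring with loss of acetone to the malonic half ester.

Step 14
Reactants: 19 acid; 22 monoallyl methylmalonate
Product: 24 allyl β-keto ester (C7 ketone, C8 methine with CO2allyl; C8 epimers), via acyl imidazolide 23 (not isolated)
Conditions: carbonyldiimidazole, THF, rt; then 22, MgCl2, Et3N, THF, rt to 40 °C; aq. citric acid
Reagents that add atoms: none
Why: Masamune-type C-acylation of the magnesium malonate half-ester enolate by the acyl imidazolide, followed by decarboxylation, gives the β-keto ester under near-neutral conditions that spare C6 and the enoate.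

Step 15
Reactants: 24 β-keto ester
Product: 26 (5S,6R)-cis-5,6-disubstituted 5,6-dihydro-2H-pyran-2-one carbinol (C5: CH2–CH(CH3)–CO–CH(CH3)–CO2allyl; C6: CH(CH3)–C≡C–CH(OH)CH3), via desilylated hydroxy ester 25 (not isolated)
Conditions: HF·pyridine, pyridine/THF, 0 °C to rt
Reagents that add atoms: none
Why: Fluoride-mediated cleavage of both silyl ethers frees the C4 hydroxyl, which lactonises onto the (Z)-enoate; the syn-aldol relationship becomes the cis-5,6 substitution.

Step 16
Reactants: 26 lactone carbinol
Product: 27 cascade precursor ynone (C6 substituent CH(CH3)–C≡C–COCH3)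
Conditions: MnO2, CH2Cl2, rt
Reagents that add atoms: none
Why: Activated MnO2 oxidises only the propargylic alcohol under neutral conditions that leave the β-keto ester and the unsaturated lactone alone.

Step 17
Reactants: 27 cascade precursor ynone
Product: 30 methyl ester of the cis-decalin dienone acid (C9 CO2CH3 on C1, C3=C4, exocyclic C2=C1'–COCH3, C8 quaternary with CH3 and CO2allyl), via bridged lactone 28 (not isolated), via potassium carboxylate 29 (not isolated)
Conditions: KOt-Bu (1.0 equiv), THF (0.01 M), −40 to 0 °C; then MeI, DMF, rt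
Reagents that add atoms: iodomethane, CI
Why: Proposed new method: KOt-Bu turns the α-methyl β-keto ester into its potassium enolate, whose C8 adds to C8a of the unsaturated δ-lactone (bond C8–C8a, ring B); the lactone enolate then adds through C1 to the ynone carbon C2 (ring A) to give the 2-oxabicyclo[2.2.2]octan-3-one 28, and after proton shuttling by tert-butanol the C3–H (γ to the new enone, the only enolisable non-bridgehead site) is removed and the bridge oxygen leaves C4 as carboxylate 29 (vinylogous E1cB), unveiling C3=C4 and the C2=C1' dienone before MeI esterifies. The closest known reaction types are the intramolecular anionic double Michael reaction (Michael–Michael ring closure to bicyclo[2.2.2]octanes) and the base-induced β-elimination opening of bridged 2-pyranone cycloadduct lactones. Ring B closes 6-exo-trig through a chair with the 6-methyl equatorial, and because the tether from C4a can reach only its own face of C8a the C4a/C8a fusion is cis; ring A closes 6-exo-dig through a boat of the lactone, and because C4–C3 is cis to C4a–C5 the C1–C2 bond forms syn to ring B, leaving C9 on the opposite face (C1 trans to C8) — C4 is a sacrificial centre that relays its configuration to C1 before becoming sp2. The quaternary C8 has no proton to quench the relay (its configuration is uncontrolled and erased in step 18), and the exocyclic geometry follows from minimised allylic 1,3-strain with the 3-methyl in the fragmenting dienolate and is confirmed by lactonisation in step 19. The step needs intramolecular addition to the lactone to beat intermolecular addition to the ynone (high dilution; the direct C8-to-C2 closure would be eight-membered) and needs the product not to react on, which is secured by exactly one equivalent of base ending as the unreactive carboxylate.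

Step 18
Reactants: 30 allyl β-keto ester
Product: 31 methyl ester of the C8–H diketone (6,8-dimethyl-7-oxo cis-decalin, C2' ketone)
Conditions: Pd(OAc)2 (cat.), PPh3, HCO2H, Et3N, THF, rt
Reagents that add atoms: none
Why: Tsuji-type deallylation–decarboxylation with formate as hydride source; protonation of the enol from the axial direction should place the 8-methyl equatorial (the thermodynamic epimer), and the buffered medium spares the dienone and the acidic C1–H.

Step 19
Reactants: 31 diketone ester
Product: 33 tricyclic δ-lactone (C9(=O)–O–C2' ring fused at C1–C2, C1'=C2 endocyclic to the lactone), via (R)-carbinol hydroxy ester 32 (not isolated)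
Conditions: (S)-2-methyl-CBS-oxazaborolidine (cat.), catecholborane, toluene, −78 °C; MeOH; then 2-hydroxypyridine (cat.), toluene, 60 °C
Reagents that add atoms: none
Why: Corey–Bakshi–Shibata reduction of the methyl alkenyl ketone (alkenyl as the large group) sets (R)-C2' under reagent control, the hindered 2,6-dimethylcyclohexanone reacts more slowly, and the carbinol held cis to C1 lactonises, which also proves the exocyclic geometry.

Step 20
Reactants: 33 lactone ketone
Product: 34 lactol with C7 alcohol (C7 and lactol carbon as epimer mixtures)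
Conditions: i-Bu2AlH (3.5 equiv), CH2Cl2, −78 °C
Reagents that add atoms: none
Why: Low-temperature hydride reduction stops the lactone at the lactol and deliberately reduces the C7 ketone, which is thereby protected as an alcohol until step 26.

Step 21
Reactants: 34 lactol; 35 2-(triphenylphosphoranylidene)propanal
Product: 36 (E)-enal C1–C9H=C10(CH3)–CHO with free C2' and C7 hydroxyls
Conditions: toluene, 80 °C
Reagents that add atoms: none
Why: Wittig reaction of the stabilised formyl ylide with the open hydroxy-aldehyde form of the lactol gives the (E)-trisubstituted enal and frees C2'–OH.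

Step 22
Reactants: 36 enal diol
Product: 37 C2' tert-butyldimethylsilyl ether
Conditions: TBSCl, imidazole, DMF, 0 °C
Reagents that add atoms: tert-butyldimethylsilyl chloride, CC(C)(C)[Si](C)(C)Cl
Why: The unhindered allylic carbinol is silylated selectively; the C7 hydroxyl flanked by two methyl-bearing carbons reacts much more slowly.

Step 23
Reactants: 37 enal; 38 ethyl 2-(triphenylphosphoranylidene)propanoate
Product: 39 ethyl (2E,4E)-dienoate (C9=C10–C11=C12–CO2Et)
Conditions: toluene, 90 °C
Reagents that add atoms: none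
Why: A stabilised Wittig reagent gives the (E)-trisubstituted C11=C12 alkene.

Step 24
Reactants: 39 dienoate
Product: 40 dienol (C13 CH2OH)
Conditions: i-Bu2AlH (3 equiv), CH2Cl2, −78 °C
Reagents that add atoms: none
Why: 1,2-Reduction of the ester to the allylic alcohol; no ketone is present at this stage.

Step 25
Reactants: 40 dienol
Product: 41 (11S,12S)-2,3-epoxy alcohol
Conditions: Ti(Oi-Pr)4 (0.3 equiv), L-(+)-diethyl tartrate (0.36 equiv), t-BuOOH, 4 Å MS, CH2Cl2, −25 °C
Reagents that add atoms: tert-butyl hydroperoxide, CC(C)(C)OO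
Why: Sharpless asymmetric epoxidation is directed by the primary allylic hydroxyl to C11=C12 only; the L-(+)-tartrate should deliver oxygen to the face giving the (11S,12S) epoxide, trans as required by the (E)-alkene.

Step 26
Reactants: 41 epoxy alcohol
Product: 42 epoxy aldehyde with the C7 ketone restored
Conditions: Dess–Martin periodinane (3 equiv), NaHCO3, CH2Cl2, 0 °C to rt
Reagents that add atoms: none
Why: One buffered oxidation turns the primary epoxy alcohol into the non-enolisable α,β-epoxy aldehyde and the C7 alcohol back into the ketone, with C6 and C8 unchanged.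

Step 27
Reactants: 42 epoxy aldehyde; 43 methyl (triphenylphosphoranylidene)acetate
Product: 44 (E)-enoate methyl ester, C2'-O-TBS
Conditions: CH2Cl2, rt
Reagents that add atoms: none
Why: The stabilised ylide reacts with the aldehyde and not with the hindered ketone, giving the (E)-C13=C14 enoate.

Step 28
Reactants: 44 silyl ether
Product: 45 methyl ester of the target
Conditions: Bu4NF, AcOH, THF, 0 °C to rt
Reagents that add atoms: none
Why: Buffered fluoride desilylation frees C2'–OH without acid that would open the doubly allylic epoxide.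

Step 29
Reactants: 45 methyl ester
Product: 46 CNP0414188.1 (target acid)
Conditions: LiOH, THF/MeOH/H2O, 0 °C to rt; aq. NaH2PO4 to pH 4
Reagents that add atoms: lithium hydroxide, [Li+].[OH-]
Why: Saponification of the enoate (C12 is quaternary, so no γ-deprotonation can open the epoxide); C6 and C8, both α to the ketone, can equilibrate here to the diequatorial target arrangement, which is favoured because allylic strain holds the C1 substituent axial and fixes the cis-decalin conformer.

## Compound list

1 | (S)-but-3-yn-2-ol | C#C[C@H](C)O | starting material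
2 | (S)-3-(tert-butyldimethylsilyloxy)but-1-yne | C#C[C@H](C)O[Si](C)(C)C(C)(C)C | intermediate
3 | 2-bromopropene | CC(Br)=C | starting material
4 | (S)-2-(tert-butyldimethylsilyloxy)-5-methylhex-5-en-3-yne | C=C(C)C#C[C@H](C)O[Si](C)(C)C(C)(C)C | intermediate
5 | B-[(5S)-5-(tert-butyldimethylsilyloxy)-2-methylhex-3-ynyl]-9-borabicyclo[3.3.1]nonane | CC(CB1C2CCCC1CCC2)C#C[C@H](C)O[Si](C)(C)C(C)(C)C | intermediate
6 | (5S)-5-(tert-butyldimethylsilyloxy)-2-methylhex-3-yn-1-ol (C2 epimers) | OCC(C)C#C[C@H](C)O[Si](C)(C)C(C)(C)C | intermediate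
7 | (5S)-5-(tert-butyldimethylsilyloxy)-2-methylhex-3-ynal (C2 epimers) | O=CC(C)C#C[C@H](C)O[Si](C)(C)C(C)(C)C | intermediate
8 | (R)-4-benzyl-3-propanoyl-1,3-oxazolidin-2-one | CCC(=O)N1[C@H](Cc2ccccc2)COC1=O | starting material
9 | tert-butyl acrylate | C=CC(=O)OC(C)(C)C | starting material
10 | tert-butyl (4S)-5-[(4R)-4-benzyl-2-oxo-1,3-oxazolidin-3-yl]-4-methyl-5-oxopentanoate | CC(C)(C)OC(=O)CC[C@H](C)C(=O)N1[C@H](Cc2ccccc2)COC1=O | intermediate
11 | (4S)-5-[(4R)-4-benzyl-2-oxo-1,3-oxazolidin-3-yl]-4-methyl-5-oxopentanoic acid | OC(=O)CC[C@H](C)C(=O)N1[C@H](Cc2ccccc2)COC1=O | intermediate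
12 | (R)-4-benzyl-1,3-thiazolidine-2-thione | S=C1N[C@H](Cc2ccccc2)CS1 | starting material
13 | N-acylthiazolidinethione of 11 (C8a thioimide, C7 oxazolidinone imide) | O=C(CC[C@H](C)C(=O)N1[C@H](Cc2ccccc2)COC1=O)N1[C@H](Cc2ccccc2)CSC1=S | intermediate
14 | Evans-syn aldol adduct (C4a R, C4 S, C3 epimers) | O=C([C@H](C[C@H](C)C(=O)N1[C@H](Cc2ccccc2)COC1=O)[C@@H](O)C(C)C#C[C@H](C)O[Si](C)(C)C(C)(C)C)N1[C@H](Cc2ccccc2)CSC1=S | intermediate
15 | triethylsilyl ether of 14 | O=C([C@H](C[C@H](C)C(=O)N1[C@H](Cc2ccccc2)COC1=O)[C@@H](O[Si](CC)(CC)CC)C(C)C#C[C@H](C)O[Si](C)(C)C(C)(C)C)N1[C@H](Cc2ccccc2)CSC1=S | intermediate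
16 | C8a aldehyde from 15 | O=C[C@H](C[C@H](C)C(=O)N1[C@H](Cc2ccccc2)COC1=O)[C@@H](O[Si](CC)(CC)CC)C(C)C#C[C@H](C)O[Si](C)(C)C(C)(C)C | intermediate
17 | methyl bis(2,2,2-trifluoroethyl)phosphonoacetate | COC(=O)CP(=O)(OCC(F)(F)F)OCC(F)(F)F | starting material
18 | methyl (Z)-enoate with C7 oxazolidinone imide | COC(=O)/C=C\[C@H](C[C@H](C)C(=O)N1[C@H](Cc2ccccc2)COC1=O)[C@@H](O[Si](CC)(CC)CC)C(C)C#C[C@H](C)O[Si](C)(C)C(C)(C)C | intermediate
19 | C7 carboxylic acid of the (Z)-enoate | COC(=O)/C=C\[C@H](C[C@H](C)C(O)=O)[C@@H](O[Si](CC)(CC)CC)C(C)C#C[C@H](C)O[Si](C)(C)C(C)(C)C | intermediate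
20 | 2,2,5-trimethyl-1,3-dioxane-4,6-dione | CC1C(=O)OC(C)(C)OC1=O | starting material
21 | prop-2-en-1-ol | C=CCO | starting material
22 | 3-(allyloxy)-2-methyl-3-oxopropanoic acid | CC(C(=O)O)C(=O)OCC=C | intermediate
23 | acyl imidazolide of 19 | COC(=O)/C=C\[C@H](C[C@H](C)C(=O)n1ccnc1)[C@@H](O[Si](CC)(CC)CC)C(C)C#C[C@H](C)O[Si](C)(C)C(C)(C)C | intermediate
24 | allyl β-keto ester (Z)-enoate (C8 epimers) | COC(=O)/C=C\[C@H](C[C@H](C)C(=O)C(C)C(=O)OCC=C)[C@@H](O[Si](CC)(CC)CC)C(C)C#C[C@H](C)O[Si](C)(C)C(C)(C)C | intermediate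
25 | desilylated hydroxy (Z)-enoate | COC(=O)/C=C\[C@H](C[C@H](C)C(=O)C(C)C(=O)OCC=C)[C@@H](O)C(C)C#C[C@H](C)O | intermediate
26 | (5S,6R)-cis-5,6-disubstituted 5,6-dihydro-2H-pyran-2-one carbinol | O=C1C=C[C@H](C[C@H](C)C(=O)C(C)C(=O)OCC=C)[C@H](C(C)C#C[C@H](C)O)O1 | intermediate
27 | cascade precursor: (5S,6R)-cis-dihydropyranone with β-keto ester chain at C5, ynone chain at C6 | O=C1C=C[C@H](C[C@H](C)C(=O)C(C)C(=O)OCC=C)[C@H](C(C)C#CC(C)=O)O1 | intermediate
28 | bridged lactone: 2-oxabicyclo[2.2.2]octan-3-one fused to ring B, exocyclic enone | O=C1O[C@H]2C(C)/C(=C/C(C)=O)[C@@H]1[C@H]3[C@@H]2C[C@H](C)C(=O)C3(C)C(=O)OCC=C | intermediate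
29 | potassium carboxylate of the cis-decalin dienone acid | CC1=C[C@H]2C[C@H](C)C(=O)C(C)(C(=O)OCC=C)[C@H]2[C@H](C(=O)[O-])/C1=C\C(C)=O.[K+] | intermediate
30 | methyl ester of the cis-decalin dienone acid, C8 quaternary (CH3, CO2allyl) | CC1=C[C@H]2C[C@H](C)C(=O)C(C)(C(=O)OCC=C)[C@H]2[C@H](C(=O)OC)/C1=C\C(C)=O | intermediate
31 | methyl ester, C8–H diketone | CC1=C[C@H]2C[C@H](C)C(=O)[C@H](C)[C@H]2[C@H](C(=O)OC)/C1=C\C(C)=O | intermediate
32 | (R)-C2' carbinol hydroxy ester | CC1=C[C@H]2C[C@H](C)C(=O)[C@H](C)[C@H]2[C@H](C(=O)OC)/C1=C\[C@@H](C)O | intermediate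
33 | tricyclic δ-lactone (C9–O–C2') | CC1=C[C@H]2C[C@H](C)C(=O)[C@H](C)[C@H]2[C@@H]2C(=O)O[C@H](C)C=C12 | intermediate
34 | lactol with C7 alcohol (C7 and lactol epimers) | CC1=C[C@H]2C[C@H](C)C(O)[C@H](C)[C@H]2[C@@H]2C(O)O[C@H](C)C=C12 | intermediate
35 | 2-(triphenylphosphoranylidene)propanal | CC(C=O)=P(c1ccccc1)(c1ccccc1)c1ccccc1 | starting material
36 | (E)-enal with C2' and C7 hydroxyls | CC1=C[C@H]2C[C@H](C)C(O)[C@H](C)[C@H]2[C@H](/C=C(\C)C=O)/C1=C\[C@@H](C)O | intermediate
37 | (E)-enal, C2'-O-TBS, C7 alcohol | CC1=C[C@H]2C[C@H](C)C(O)[C@H](C)[C@H]2[C@H](/C=C(\C)C=O)/C1=C\[C@@H](C)O[Si](C)(C)C(C)(C)C | intermediate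
38 | ethyl 2-(triphenylphosphoranylidene)propanoate | CCOC(=O)C(C)=P(c1ccccc1)(c1ccccc1)c1ccccc1 | starting material
39 | ethyl (2E,4E)-dienoate | CC1=C[C@H]2C[C@H](C)C(O)[C@H](C)[C@H]2[C@H](/C=C(\C)/C=C(\C)C(=O)OCC)/C1=C\[C@@H](C)O[Si](C)(C)C(C)(C)C | intermediate
40 | (2E,4E)-dienol | CC1=C[C@H]2C[C@H](C)C(O)[C@H](C)[C@H]2[C@H](/C=C(\C)/C=C(\C)CO)/C1=C\[C@@H](C)O[Si](C)(C)C(C)(C)C | intermediate
41 | (11S,12S)-epoxy alcohol | CC1=C[C@H]2C[C@H](C)C(O)[C@H](C)[C@H]2[C@H](/C=C(\C)[C@@H]2O[C@@]2(C)CO)/C1=C\[C@@H](C)O[Si](C)(C)C(C)(C)C | intermediate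
42 | epoxy aldehyde, C7 ketone | CC1=C[C@H]2C[C@H](C)C(=O)[C@H](C)[C@H]2[C@H](/C=C(\C)[C@@H]2O[C@@]2(C)C=O)/C1=C\[C@@H](C)O[Si](C)(C)C(C)(C)C | intermediate
43 | methyl (triphenylphosphoranylidene)acetate | COC(=O)C=P(c1ccccc1)(c1ccccc1)c1ccccc1 | starting material
44 | methyl ester of the target, C2'-O-TBS | CC1=C[C@H]2C[C@H](C)C(=O)[C@H](C)[C@H]2[C@H](/C=C(\C)[C@@H]2O[C@@]2(C)/C=C/C(=O)OC)/C1=C\[C@@H](C)O[Si](C)(C)C(C)(C)C | intermediate
45 | methyl ester of the target | CC1=C[C@H]2C[C@H](C)C(=O)[C@H](C)[C@H]2[C@H](/C=C(\C)[C@@H]2O[C@@]2(C)/C=C/C(=O)OC)/C1=C\[C@@H](C)O | intermediate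
46 | CNP0414188.1 | CC1=C[C@H]2C[C@H](C)C(=O)[C@H](C)[C@H]2[C@H](/C=C(\C)[C@@H]2O[C@@]2(C)/C=C/C(=O)O)/C1=C\[C@@H](C)O | target

## Step count and risks

Total step count: 29. Longest linear sequence: 25 steps (steps 1–4, 8–12, 14–29).

Steps most likely to fail:

Step 17 (proposed new method). The anionic relay may be interrupted by proton transfer to the lactone enolate (from C3–H or from tert-butanol) before ring A closes, and free alkoxide may deconjugate the dienone or epimerise C4a. The fallback gives up the one-flask relay for an interrupted sequence of separately known reactions, setting out from 27 and returning at 30. KN(SiMe3)2 (1.0 equiv) in THF at −78 to −40 °C without any alcohol runs only the tandem double Michael addition under kinetic, aprotic control; an acetic acid quench at −78 °C allows the bridged lactone 28 to be isolated. DBU in CH2Cl2 at 0 °C then opens the lactone by the known β-elimination of bridged lactones to the free dienone acid F1, and Me3SiCHN2 in MeOH/toluene gives 30.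

Step 21. In the open hydroxy-aldehyde form at 80 °C the exocyclic double bond may migrate into conjugation with the aldehyde (loss of the C1 centre), and the formyl ylide may homologate twice. The fallback sets out from 34 and returns at 37, using a more nucleophilic ester ylide at lower temperature and adjusting the oxidation level afterwards. Ylide 38 in CH2Cl2 at 40 °C should give the hydroxy enoate F2; TBSCl/imidazole gives the silyl ether F3; i-Bu2AlH at −78 °C gives the allylic alcohol F4; MnO2 oxidises only the allylic primary alcohol to enal 37.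

Step 25. The doubly allylic epoxy alcohol may be opened or rearranged by the titanium alkoxide medium, and the free C7 hydroxyl may retard turnover. The fallback sets out from 40 and returns at 42, replacing the hydroxyl-directed electrophilic epoxidation by a nucleophilic one. MnO2 oxidises 40 to the dienal F5; an iminium-type amine-catalysed epoxidation of the α-branched enal (9-amino-9-deoxy-epi-cinchona alkaloid salt, aqueous H2O2, dioxane, rt), with the alkaloid pseudo-enantiomer chosen for the (11S,12R) sense, should give the epoxy aldehyde F6 at the C11=C12 bond only; Dess–Martin periodinane then oxidises the C7 alcohol to give 42.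

Further compounds
F1 | step 17 | free cis-decalin dienone acid (C9 CO2H, C8 quaternary) | CC1=C[C@H]2C[C@H](C)C(=O)C(C)(C(=O)OCC=C)[C@H]2[C@H](C(=O)O)/C1=C\C(C)=O
F2 | step 21 | ethyl (E)-enoate with C2' and C7 hydroxyls | CC1=C[C@H]2C[C@H](C)C(O)[C@H](C)[C@H]2[C@H](/C=C(\C)C(=O)OCC)/C1=C\[C@@H](C)O
F3 | step 21 | ethyl (E)-enoate, C2'-O-TBS | CC1=C[C@H]2C[C@H](C)C(O)[C@H](C)[C@H]2[C@H](/C=C(\C)C(=O)OCC)/C1=C\[C@@H](C)O[Si](C)(C)C(C)(C)C
F4 | step 21 | (E)-allylic alcohol, C2'-O-TBS | CC1=C[C@H]2C[C@H](C)C(O)[C@H](C)[C@H]2[C@H](/C=C(\C)CO)/C1=C\[C@@H](C)O[Si](C)(C)C(C)(C)C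
F5 | step 25 | (2E,4E)-dienal, C7 alcohol | CC1=C[C@H]2C[C@H](C)C(O)[C@H](C)[C@H]2[C@H](/C=C(\C)/C=C(\C)C=O)/C1=C\[C@@H](C)O[Si](C)(C)C(C)(C)C
F6 | step 25 | (11S,12R)-epoxy aldehyde, C7 alcohol | CC1=C[C@H]2C[C@H](C)C(O)[C@H](C)[C@H]2[C@H](/C=C(\C)[C@@H]2O[C@@]2(C)C=O)/C1=C\[C@@H](C)O[Si](C)(C)C(C)(C)C
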